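**Retrosynthetic overview**
- The last bond cut is indole C2–C(CH3)2. The target comes from the symmetric 2,5-di(indol-3-yl)-3,6-dimethoxyquinone and B-prenyl-9-BBN: one indole is chlorinated at C3 (which breaks its aromaticity and the C2h symmetry of the quinone in one event), allylborated at C2 with allylic transposition, then rearomatised.
- The symmetric dimethoxyquinone comes from 2,5-dibromo-3,6-di(indol-3-yl)quinone by double bromide-for-methoxide exchange.
- The dibromide comes from bromanil and two molecules of indole by double addition–elimination (2,5-pattern).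
- B-prenyl-9-BBN comes from 9-BBN and 3-methylbuta-1,2-diene.
- No ring is built: both indoles and the quinone ring are bought. Bonds are made in the order quinone–indole (twice), C–OMe (twice), indole C2–quaternary carbon.

Assumption: the target has no stereocentre and rotation about the indole–quinone bonds is taken as free, so the compound is achiral and there is no enantiomer to select.

**Step 1**
Reactants: 1 indole (2.1 equiv); 2 bromanil (tetrabromo-1,4-benzoquinone)
Product: 4 2,5-dibromo-3,6-di(1H-indol-3-yl)cyclohexa-2,5-diene-1,4-dione, via mono(indolyl)tribromoquinone 3 (not isolated)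
Conditions: Cs2CO3 (4 equiv), MeCN, 23 °C, 16 h, dark; water, filtration or chromatography
Reagents that add atoms: none
Why: Vinylic nucleophilic substitution (addition–elimination) by indole C3 on the tetrahaloquinone; the first indolyl group is a vinylogous donor that deactivates the carbonyl it conjugates with, so the second indole attacks the bromine-bearing carbon para to the first, as amines do on chloranil.

**Step 2**
Reactants: 4 2,5-dibromo-3,6-di(1H-indol-3-yl)cyclohexa-2,5-diene-1,4-dione
Product: 6 2,5-di(1H-indol-3-yl)-3,6-dimethoxycyclohexa-2,5-diene-1,4-dione (asterriquinone D), via bromo(methoxy)quinone 5 (not isolated)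
Conditions: NaOMe (6 equiv), MeOH–THF 1:1, 50 °C, 4 h; AcOH quench
Reagents that add atoms: sodium methoxide (NaOMe), [Na+].[O-]C
Why: Addition–elimination of methoxide at each bromine-bearing carbon (the β-carbon of an enone) with bromide as leaving group; under anhydrous conditions the exchange stops at the dimethoxyquinone, and the reversibly deprotonated indole N–H groups are restored by the AcOH quench.

**Step 3**
Reactants: 7 9-borabicyclo[3.3.1]nonane (9-BBN, 0.5 M in THF); 8 3-methylbuta-1,2-diene (1.05 equiv)
Product: 9 B-prenyl-9-BBN, 9-(3-methylbut-2-en-1-yl)-9-borabicyclo[3.3.1]nonane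
Conditions: THF, 0 → 23 °C, 2 h, argon; used as the resulting ca. 0.5 M solution
Reagents that add atoms: none
Why: Hydroboration of the allene places boron on the unsubstituted terminal carbon and hydrogen on the central carbon, giving the allylic borane in a pure addition in which every atom of both partners ends up in 9.

**Step 4**
Reactants: 6 2,5-di(1H-indol-3-yl)-3,6-dimethoxycyclohexa-2,5-diene-1,4-dione; 9 B-prenyl-9-BBN (1.05 equiv)
Product: 12 2-(1H-indol-3-yl)-3,6-dimethoxy-5-[2-(2-methylbut-3-en-2-yl)-1H-indol-3-yl]cyclohexa-2,5-diene-1,4-dione (target CNP0103667.0), via 3-chloroindolenine 10 (not isolated), via N-boryl chloroindoline 11 (not isolated)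
Conditions: Et3N (1.2 equiv), t-BuOCl (0.95 equiv), THF, −78 °C, 30 min; then 9 in THF, −78 → 0 °C, 3 h, then 23 °C, 1 h; H2O quench; chromatography, unreacted 6 recycled
Reagents that add atoms: compound 9, B-prenyl-9-BBN, CC(C)=CCB1C2CCCC1CCC2 (tert-butyl hypochlorite, CC(C)(C)OCl, puts chlorine only into 10 and 11, none into 12)
Why: Proposed new method: tert-butyl hypochlorite chlorinates one indole at C3 (through the N-chloroindole) to the dearomatised 3-chloro-3H-indole 10, which ends the C2h symmetry of 6 and makes the quinone more electron-poor so that the remaining indole is somewhat less nucleophilic and mono-chlorination is favoured; the C2=N bond of 10 binds the boron of 9 and receives the prenyl group at its γ-carbon through a six-membered chair transition state (allylboration with allylic transposition, forming the quaternary 1,1-dimethylallyl carbon), and loss of HCl from 11 restores the indole; the quinone carbonyls are each flanked by two fully substituted carbons and deactivated as vinylogous ester/amide carbonyls, so the unhindered chlorine-activated aldimine should win at −78 °C; the closest known reaction type is the Danishefsky reverse prenylation of 3-substituted indoles through 3-chloroindolenines with B-prenyl-9-BBN, applied here to a quinone-bearing bis-indole; no stereocentre survives into 12.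

**Compound list**
1 | indole | c1ccc2[nH]ccc2c1 | starting material
2 | bromanil (2,3,5,6-tetrabromocyclohexa-2,5-diene-1,4-dione) | O=C1C(Br)=C(Br)C(=O)C(Br)=C1Br | starting material
3 | 2,3,5-tribromo-6-(1H-indol-3-yl)cyclohexa-2,5-diene-1,4-dione, formed and consumed in the flask in step 1 | O=C1C(Br)=C(Br)C(=O)C(c2c[nH]c3ccccc23)=C1Br | intermediate
4 | 2,5-dibromo-3,6-di(1H-indol-3-yl)cyclohexa-2,5-diene-1,4-dione | O=C1C(Br)=C(c2c[nH]c3ccccc23)C(=O)C(Br)=C1c1c[nH]c2ccccc12 | intermediate
5 | 2-bromo-3,6-di(1H-indol-3-yl)-5-methoxycyclohexa-2,5-diene-1,4-dione, formed and consumed in the flask in step 2 | O=C1C(Br)=C(c2c[nH]c3ccccc23)C(=O)C(OC)=C1c1c[nH]c2ccccc12 | intermediate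
6 | 2,5-di(1H-indol-3-yl)-3,6-dimethoxycyclohexa-2,5-diene-1,4-dione (asterriquinone D) | COC1=C(c2c[nH]c3ccccc23)C(=O)C(OC)=C(c2c[nH]c3ccccc23)C1=O | intermediate
7 | 9-borabicyclo[3.3.1]nonane (9-BBN) | B1C2CCCC1CCC2 | starting material
8 | 3-methylbuta-1,2-diene | CC(C)=C=C | starting material
9 | B-prenyl-9-BBN, 9-(3-methylbut-2-en-1-yl)-9-borabicyclo[3.3.1]nonane | CC(C)=CCB1C2CCCC1CCC2 | intermediate
10 | 2-(3-chloro-3H-indol-3-yl)-5-(1H-indol-3-yl)-3,6-dimethoxycyclohexa-2,5-diene-1,4-dione, racemic, formed and consumed in the flask in step 4 | COC1=C(C2(Cl)C=Nc3ccccc32)C(=O)C(OC)=C(c2c[nH]c3ccccc23)C1=O | intermediate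
11 | 2-[1-(9-borabicyclo[3.3.1]nonan-9-yl)-3-chloro-2-(2-methylbut-3-en-2-yl)-2,3-dihydro-1H-indol-3-yl]-5-(1H-indol-3-yl)-3,6-dimethoxycyclohexa-2,5-diene-1,4-dione, mixture of stereoisomers, formed and consumed in the flask in step 4 | COC1=C(C2(Cl)C(C(C)(C)C=C)N(B3C4CCCC3CCC4)c3ccccc32)C(=O)C(OC)=C(c2c[nH]c3ccccc23)C1=O | intermediate
12 | 2-(1H-indol-3-yl)-3,6-dimethoxy-5-[2-(2-methylbut-3-en-2-yl)-1H-indol-3-yl]cyclohexa-2,5-diene-1,4-dione | C=CC(C)(C)c1[nH]c2ccccc2c1C1=C(OC)C(=O)C(c2c[nH]c3ccccc23)=C(OC)C1=O | target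

**Step count**
Total: 4 steps (steps 1, 2 and 4 on the main line, step 3 a reagent preparation). Longest linear sequence: 3 steps (1 → 4 → 6 → 12).

**Steps most likely to fail, and fallbacks**

Step 4 is the riskiest. The allylborane may attack a quinone carbonyl or be protonolysed by the free indole N–H, chlorination may not stay on one indole, and some doubly prenylated product is expected. The fallback sets out from 6 and comes back at 12. NBS (1.0 equiv, THF, −78 → 0 °C) brominates one indole at C2, through the 3-bromoindolenine and a 1,2-bromine shift, to 2-(2-bromo-1H-indol-3-yl)-5-(1H-indol-3-yl)-3,6-dimethoxycyclohexa-2,5-diene-1,4-dione F1. A branch-selective Suzuki–Miyaura allylation of F1 with commercial 3-methylbut-2-enylboronic acid pinacol ester (Pd(OAc)2, a bulky biaryl dialkylphosphine chosen for γ-selectivity, K3PO4, THF–H2O, 40 °C) then forms the C2–quaternary carbon bond by reductive elimination from the γ-bound allylpalladium species and gives 12. This replaces the allylborane with a cross-coupling that keeps nucleophilic allylmetal away from the quinone carbonyls.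

Step 1 is next. Unsubstituted indole may give N-attack or mixtures of 2,5- and 2,6-isomers with bromanil under base. The fallback sets out from 1 and comes back at 6. Indole 1 adds under acid (AcOH, or catalytic HCl in THF, 23 °C) to commercial 2,5-dichloro-1,4-benzoquinone, whose two free C–H positions fix the substitution pattern, to give 2,5-dichloro-3-(1H-indol-3-yl)benzene-1,4-diol F2. DDQ oxidises this to 2,5-dichloro-3-(1H-indol-3-yl)cyclohexa-2,5-diene-1,4-dione F3. A second round with 1 gives 2,5-dichloro-3,6-di(1H-indol-3-yl)benzene-1,4-diol F4 and, after DDQ, 2,5-dichloro-3,6-di(1H-indol-3-yl)cyclohexa-2,5-diene-1,4-dione F5. NaOMe under the conditions of step 2 then replaces both chlorides, through 2-chloro-3,6-di(1H-indol-3-yl)-5-methoxycyclohexa-2,5-diene-1,4-dione F6, and delivers 6.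

Step 2 is third. The indolide anions formed under NaOMe may slow the second exchange, or adventitious hydroxide may give partly demethylated material. The fallback sets out from 4 and comes back at 6. NaOH in MeOH–H2O at reflux hydrolyses 4, through 2-bromo-5-hydroxy-3,6-di(1H-indol-3-yl)cyclohexa-2,5-diene-1,4-dione F7, to 2,5-dihydroxy-3,6-di(1H-indol-3-yl)cyclohexa-2,5-diene-1,4-dione F8, isolated after acidification with HCl. TMSCHN2 (MeOH–toluene, 23 °C) then methylates the two acidic vinylogous-acid hydroxyls, through 2-hydroxy-3,6-di(1H-indol-3-yl)-5-methoxycyclohexa-2,5-diene-1,4-dione F9, to 6 without touching the indole N–H.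

**Further compounds**
F1 | step 4 | 2-(2-bromo-1H-indol-3-yl)-5-(1H-indol-3-yl)-3,6-dimethoxycyclohexa-2,5-diene-1,4-dione | COC1=C(c2c(Br)[nH]c3ccccc23)C(=O)C(OC)=C(c2c[nH]c3ccccc23)C1=O
F2 | step 1 | 2,5-dichloro-3-(1H-indol-3-yl)benzene-1,4-diol | Oc1cc(Cl)c(O)c(-c2c[nH]c3ccccc23)c1Cl
F3 | step 1 | 2,5-dichloro-3-(1H-indol-3-yl)cyclohexa-2,5-diene-1,4-dione | O=C1C=C(Cl)C(=O)C(c2c[nH]c3ccccc23)=C1Cl
F4 | step 1 | 2,5-dichloro-3,6-di(1H-indol-3-yl)benzene-1,4-diol | Oc1c(Cl)c(-c2c[nH]c3ccccc23)c(O)c(Cl)c1-c1c[nH]c2ccccc12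
F5 | step 1 | 2,5-dichloro-3,6-di(1H-indol-3-yl)cyclohexa-2,5-diene-1,4-dione | O=C1C(Cl)=C(c2c[nH]c3ccccc23)C(=O)C(Cl)=C1c1c[nH]c2ccccc12
F6 | step 1 | 2-chloro-3,6-di(1H-indol-3-yl)-5-methoxycyclohexa-2,5-diene-1,4-dione | O=C1C(Cl)=C(c2c[nH]c3ccccc23)C(=O)C(OC)=C1c1c[nH]c2ccccc12
F7 | step 2 | 2-bromo-5-hydroxy-3,6-di(1H-indol-3-yl)cyclohexa-2,5-diene-1,4-dione | O=C1C(Br)=C(c2c[nH]c3ccccc23)C(=O)C(O)=C1c1c[nH]c2ccccc12
F8 | step 2 | 2,5-dihydroxy-3,6-di(1H-indol-3-yl)cyclohexa-2,5-diene-1,4-dione | O=C1C(O)=C(c2c[nH]c3ccccc23)C(=O)C(O)=C1c1c[nH]c2ccccc12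
F9 | step 2 | 2-hydroxy-3,6-di(1H-indol-3-yl)-5-methoxycyclohexa-2,5-diene-1,4-dione | O=C1C(O)=C(c2c[nH]c3ccccc23)C(=O)C(OC)=C1c1c[nH]c2ccccc12
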